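**Retrosynthetic overview**
1. Target 27 ⇒ α-ketol 24 + tiglic acid 25 (esterification last; the C1 ketone is unmasked just before).
2. The E-enone C3′=C4′ ⇒ crossed aldol addition of the lithium enolate of methyl ketone 13 (ring fragment) to aldehyde 17 (side-chain fragment), then dehydration.
3. 13 ⇒ isopropenyl compound 9 (allylic oxidation of the methyl group, MeMgBr, oxidation); 17 ⇒ 2-methylbut-3-en-2-ol 14.
4. 9 ⇒ (R)-carvone 1: C6 hydroxylation trans to C5, carbonyl reduction, hydroxyl-directed epoxidation.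
5. Rings: the carbocycle comes intact from 1; the oxirane is the only ring formed (step 5).

Convention and assumption: carvone ring locants are kept (C1 carbonyl or carbinol carbon, C2 methyl-bearing, C5 side-chain-bearing, C6 oxygenated); side chain is C1′ (on C5, carries =CH2) to C5′ (carbinol carbon); cis/trans are relative to the C5 side chain; the target is read as drawn (tiglate ester, E-enone, C5 configuration that of (R)-carvone).

**Route**

Step 1
Reactants: 1 (R)-(−)-carvone
Product: 3 carvone trimethylsilyl dienol ether, via carvone lithium dienolate 2 (not isolated)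
Conditions: LiN(iPr)2, THF, −78 °C; then Me3SiCl, −78 → 0 °C
Reagents that add atoms: chlorotrimethylsilane, C[Si](C)(C)Cl
Why: Kinetic deprotonation of the enone at C6 (α′) by the hindered amide and O-silylation give the cross-conjugated dienol ether (kinetic enolate trapping), leaving C5 untouched.

Step 2
Reactants: 3 carvone trimethylsilyl dienol ether
Product: 5 trans-6-hydroxycarvone, via trans-6-(trimethylsilyloxy)carvone 4 (not isolated)
Conditions: mCPBA (1.0 equiv), hexane/CH2Cl2, −20 °C; then 1 M HCl, THF, 0 °C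
Reagents that add atoms: 3-chloroperoxybenzoic acid (mCPBA), OOC(=O)c1cccc(Cl)c1
Why: Rubottom oxidation, in which the peracid attacks the electron-rich enol ether C1=C6 bond (far faster than the other alkenes) from the face opposite the adjacent C5 isopropenyl group, so the new C6–O bond is trans to C5 (minor cis isomer removed by chromatography).

Step 3
Reactants: 5 trans-6-hydroxycarvone
Product: 6 trans-6-(tert-butyldimethylsilyloxy)carvone
Conditions: TBSCl, imidazole, DMF, rt
Reagents that add atoms: tert-butyldimethylsilyl chloride, CC(C)(C)[Si](C)(C)Cl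
Why: Standard imidazole-promoted silylation of the secondary α-ketol hydroxyl, too mild to epimerise C6.

Step 4
Reactants: 6 trans-6-(tert-butyldimethylsilyloxy)carvone
Product: 7 allylic alcohol (1-OH cis to C5 isopropenyl; trans to 6-OTBS)
Conditions: NaBH4, CeCl3·7H2O, MeOH, −78 → −40 °C
Reagents that add atoms: none
Why: Luche 1,2-reduction, in which axial hydride delivery to the half-chair with the C5 and C6 substituents equatorial gives the equatorial C1 alcohol, cis to the isopropenyl group and trans to the silyloxy group, as in the reduction of carvone to cis-carveol.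

Step 5
Reactants: 7 allylic alcohol
Product: 8 epoxy alcohol (2,3-epoxide cis to 1-OH and to the C5 isopropenyl)
Conditions: VO(acac)2 (5 mol %), t-BuOOH, CH2Cl2, 0 °C → rt
Reagents that add atoms: tert-butyl hydroperoxide, CC(C)(C)OO
Why: Hydroxyl-directed vanadium-catalysed epoxidation reacts only at the allylic-alcohol alkene and delivers oxygen syn to the C1 hydroxyl, which sets C2 and C3 with the oxirane cis to the C5 substituent and trans to the C6 oxygen while the isopropenyl alkene is untouched.

Step 6
Reactants: 8 epoxy alcohol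
Product: 9 1-O-triethylsilyl-6-O-TBS epoxide
Conditions: Et3SiOTf, 2,6-lutidine, CH2Cl2, −78 °C
Reagents that add atoms: triethylsilyl trifluoromethanesulfonate, CC[Si](CC)(CC)OS(=O)(=O)C(F)(F)F
Why: Triflate silylation caps the hindered C1 alcohol at low temperature without touching the epoxide and gives a silyl ether that can later be cleaved in the presence of the TBS ether.

Step 7
Reactants: 9 1-O-triethylsilyl-6-O-TBS epoxide
Product: 10 primary allylic alcohol (C2′–OH)
Conditions: SeO2 (0.3 equiv), t-BuOOH, CH2Cl2, rt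
Reagents that add atoms: tert-butyl hydroperoxide, CC(C)(C)OO (oxygen relayed through SeO2, O=[Se]=O)
Why: Catalytic SeO2 allylic oxidation (ene reaction, then [2,3]-sigmatropic shift) of the only alkene attacks the methyl group because the other allylic position, the tertiary ring C5–H, is shielded by the C6 silyloxy group; some enal 11 already forms and is carried along.

Step 8
Reactants: 10 primary allylic alcohol
Product: 11 enal (C2′ aldehyde)
Conditions: Dess–Martin periodinane (DMP), pyridine, CH2Cl2, 0 °C → rt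
Reagents that add atoms: none
Why: Dess–Martin oxidation of the primary allylic alcohol under buffered conditions spares epoxide and silyl ethers and converges the step 7 mixture on the enal.

Step 9
Reactants: 11 enal
Product: 12 secondary allylic alcohol (C2′ epimers)
Conditions: MeMgBr, THF, −78 °C; then H2O (pH 7 buffer)
Reagents that add atoms: methylmagnesium bromide, C[Mg]Br
Why: Grignard 1,2-addition to the aldehyde at −78 °C leaves the epoxide alone, and the new C2′ carbinol centre (epimer mixture) is erased in the next step.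

Step 10
Reactants: 12 secondary allylic alcohol
Product: 13 α-methylene methyl ketone
Conditions: DMP, pyridine, CH2Cl2, 0 °C → rt
Reagents that add atoms: none
Why: Dess–Martin oxidation gives the 1,1-disubstituted enone without strong base, so the reactive Michael acceptor is not exposed to conjugate addition.

Step 11
Reactants: 14 2-methylbut-3-en-2-ol
Product: 15 triethyl[(2-methylbut-3-en-2-yl)oxy]silane
Conditions: Et3SiOTf, 2,6-lutidine, CH2Cl2, 0 °C
Reagents that add atoms: triethylsilyl trifluoromethanesulfonate, CC[Si](CC)(CC)OS(=O)(=O)C(F)(F)F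
Why: Triflate silylation is the reliable way to silylate a tertiary alcohol.

Step 12
Reactants: 15 triethyl[(2-methylbut-3-en-2-yl)oxy]silane
Product: 17 2-methyl-2-(triethylsilyloxy)propanal, via secondary ozonide 16 (not isolated)
Conditions: O3, CH2Cl2, −78 °C; then PPh3, −78 °C → rt
Reagents that add atoms: ozone, [O-][O+]=O
Why: Ozonolysis of the terminal alkene with reductive work-up gives the non-enolisable α-silyloxy aldehyde, the silyl ether being inert to ozone.

Step 13
Reactants: 13 α-methylene methyl ketone; 17 2-methyl-2-(triethylsilyloxy)propanal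
Product: 19 aldol adduct (C4′ epimers), via cross-conjugated lithium enolate 18 (not isolated)
Conditions: LiN(iPr)2, THF, −78 °C (13 added slowly to the base); then 17, −78 °C; AcOH quench at −78 °C
Reagents that add atoms: none
Why: Crossed aldol addition, in which the ketone has α-hydrogens only on its methyl group (one kinetic enolate) and the aldehyde cannot enolise; the C4′ carbinol forms as an epimer mixture that the following dehydration removes.

Step 14
Reactants: 19 aldol adduct
Product: 21 E-dienone, via C4′ mesylate 20 (not isolated)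
Conditions: MsCl, Et3N (excess), CH2Cl2, 0 °C → rt
Reagents that add atoms: none
Why: Mesylation and in situ E1cB elimination complete the aldol condensation and give the conjugated enone with the thermodynamically favoured E geometry, enforced by the bulky silyloxy-bearing quaternary carbon.

Step 15
Reactants: 21 E-dienone
Product: 22 diol (1-OH and C5′-OH free; 6-OTBS kept)
Conditions: pyridinium p-toluenesulfonate (PPTS, cat.), MeOH/CH2Cl2, 0 °C → rt
Reagents that add atoms: none
Why: Acid-catalysed methanolysis cleaves both triethylsilyl ethers far faster than the secondary TBS ether (selective desilylation), freeing the C1 and tertiary alcohols while C6 stays protected; 22 is oxidised at once.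

Step 16
Reactants: 22 diol
Product: 23 epoxy ketone (C1=O; 6-OTBS)
Conditions: DMP, pyridine, CH2Cl2, 0 °C
Reagents that add atoms: none
Why: Dess–Martin oxidation converts the only oxidisable alcohol (secondary, C1) into the α,β-epoxy ketone under near-neutral conditions that do not epimerise C6, and the tertiary alcohol cannot react.

Step 17
Reactants: 23 epoxy ketone
Product: 24 α-ketol (6-OH and C5′-OH free)
Conditions: HF·pyridine, pyridine, THF, 0 °C → rt
Reagents that add atoms: none
Why: Buffered HF·pyridine desilylation removes the TBS group of the α-silyloxy ketone without base, so C6 is not epimerised and the epoxy ketone and dienone survive.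

Step 18
Reactants: 24 α-ketol; 25 tiglic acid
Product: 27 target tiglate, via tigloyl 2,4,6-trichlorobenzoic anhydride 26 (not isolated)
Conditions: 25 (1.2 equiv), 2,4,6-Cl3C6H2COCl, Et3N, toluene, rt; then 24, 4-(dimethylamino)pyridine (DMAP), 0 °C → rt
Reagents that add atoms: none
Why: Yamaguchi esterification, in which the mixed anhydride acylates the secondary α-ketol hydroxyl much faster than the tertiary alcohol, the E-configured tiglate does not isomerise, and C6 keeps its configuration because only the O–H bond reacts.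

**Compound list**
1 | (R)-(−)-carvone, (5R)-2-methyl-5-(prop-1-en-2-yl)cyclohex-2-en-1-one | C=C(C)[C@@H]1CC=C(C)C(=O)C1 | starting material
2 | carvone lithium dienolate (O–Li on C1; C1=C6 and C2=C3; not isolated) | C=C(C)[C@@H]1CC=C(C)C(O[Li])=C1 | intermediate
3 | carvone trimethylsilyl dienol ether, (R)-trimethyl{[6-methyl-3-(prop-1-en-2-yl)cyclohexa-1,5-dien-1-yl]oxy}silane | C=C(C)[C@@H]1CC=C(C)C(O[Si](C)(C)C)=C1 | intermediate
4 | trans-6-(trimethylsilyloxy)carvone (6-O trans to isopropenyl; not isolated) | C=C(C)[C@@H]1CC=C(C)C(=O)[C@H]1O[Si](C)(C)C | intermediate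
5 | trans-6-hydroxycarvone, (5S,6S)-6-hydroxy-2-methyl-5-(prop-1-en-2-yl)cyclohex-2-en-1-one | C=C(C)[C@@H]1CC=C(C)C(=O)[C@H]1O | intermediate
6 | trans-6-(tert-butyldimethylsilyloxy)carvone (5S,6S) | C=C(C)[C@@H]1CC=C(C)C(=O)[C@H]1O[Si](C)(C)C(C)(C)C | intermediate
7 | allylic alcohol: 6-(TBS-oxy)-2-methyl-5-isopropenylcyclohex-2-en-1-ol, 1-OH cis to isopropenyl, 6-OTBS trans to both | C=C(C)[C@@H]1CC=C(C)[C@H](O)[C@H]1O[Si](C)(C)C(C)(C)C | intermediate
8 | epoxy alcohol: 2,3-epoxide of 7, oxirane O and 1-OH both cis to the C5 isopropenyl, 6-OTBS trans | C=C(C)[C@@H]1C[C@@H]2O[C@]2(C)[C@H](O)[C@H]1O[Si](C)(C)C(C)(C)C | intermediate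
9 | 1-O-triethylsilyl ether of 8 | C=C(C)[C@@H]1C[C@@H]2O[C@]2(C)[C@H](O[Si](CC)(CC)CC)[C@H]1O[Si](C)(C)C(C)(C)C | intermediate
10 | primary allylic alcohol: C5 substituent 3-hydroxyprop-1-en-2-yl, ring as in 9 | C=C(CO)[C@@H]1C[C@@H]2O[C@]2(C)[C@H](O[Si](CC)(CC)CC)[C@H]1O[Si](C)(C)C(C)(C)C | intermediate
11 | enal: C5 substituent 3-oxoprop-1-en-2-yl, ring as in 9 | C=C(C=O)[C@@H]1C[C@@H]2O[C@]2(C)[C@H](O[Si](CC)(CC)CC)[C@H]1O[Si](C)(C)C(C)(C)C | intermediate
12 | secondary allylic alcohol: C5 substituent 3-hydroxybut-1-en-2-yl (C2′ epimers), ring as in 9 | C=C(C(C)O)[C@@H]1C[C@@H]2O[C@]2(C)[C@H](O[Si](CC)(CC)CC)[C@H]1O[Si](C)(C)C(C)(C)C | intermediate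
13 | α-methylene methyl ketone: C5 substituent 3-oxobut-1-en-2-yl, ring as in 9 | C=C(C(C)=O)[C@@H]1C[C@@H]2O[C@]2(C)[C@H](O[Si](CC)(CC)CC)[C@H]1O[Si](C)(C)C(C)(C)C | intermediate
14 | 2-methylbut-3-en-2-ol | C=CC(C)(C)O | starting material
15 | triethyl[(2-methylbut-3-en-2-yl)oxy]silane | C=CC(C)(C)O[Si](CC)(CC)CC | intermediate
16 | secondary ozonide, 3-[2-(triethylsilyloxy)propan-2-yl]-1,2,4-trioxolane (not isolated) | CC(C)(O[Si](CC)(CC)CC)C1OCOO1 | intermediate
17 | 2-methyl-2-(triethylsilyloxy)propanal | CC(C)(O[Si](CC)(CC)CC)C=O | intermediate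
18 | cross-conjugated lithium enolate of 13 (O–Li on C2′, C2′=C3′H2; not isolated) | C=C(C(=C)O[Li])[C@@H]1C[C@@H]2O[C@]2(C)[C@H](O[Si](CC)(CC)CC)[C@H]1O[Si](C)(C)C(C)(C)C | intermediate
19 | aldol adduct: C5 substituent 5-hydroxy-6-methyl-3-oxo-6-(triethylsilyloxy)hept-1-en-2-yl (C4′ epimers), ring as in 9 | C=C(C(=O)CC(O)C(C)(C)O[Si](CC)(CC)CC)[C@@H]1C[C@@H]2O[C@]2(C)[C@H](O[Si](CC)(CC)CC)[C@H]1O[Si](C)(C)C(C)(C)C | intermediate
20 | C4′ methanesulfonate of 19 (not isolated) | C=C(C(=O)CC(OS(C)(=O)=O)C(C)(C)O[Si](CC)(CC)CC)[C@@H]1C[C@@H]2O[C@]2(C)[C@H](O[Si](CC)(CC)CC)[C@H]1O[Si](C)(C)C(C)(C)C | intermediate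
21 | E-dienone: C5 substituent (4E)-6-methyl-3-oxo-6-(triethylsilyloxy)hepta-1,4-dien-2-yl, 1-OTES, 6-OTBS | C=C(C(=O)/C=C/C(C)(C)O[Si](CC)(CC)CC)[C@@H]1C[C@@H]2O[C@]2(C)[C@H](O[Si](CC)(CC)CC)[C@H]1O[Si](C)(C)C(C)(C)C | intermediate
22 | diol: 1-OH and C5′-OH free, 6-OTBS, E-dienone side chain | C=C(C(=O)/C=C/C(C)(C)O)[C@@H]1C[C@@H]2O[C@]2(C)[C@H](O)[C@H]1O[Si](C)(C)C(C)(C)C | intermediate
23 | epoxy ketone: C1=O, 2,3-epoxide cis to C5 side chain, 6-OTBS trans, C5′-OH free | C=C(C(=O)/C=C/C(C)(C)O)[C@@H]1C[C@@H]2O[C@]2(C)C(=O)[C@H]1O[Si](C)(C)C(C)(C)C | intermediate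
24 | α-ketol: as 23 with free 6-OH | C=C(C(=O)/C=C/C(C)(C)O)[C@@H]1C[C@@H]2O[C@]2(C)C(=O)[C@H]1O | intermediate
25 | tiglic acid, (E)-2-methylbut-2-enoic acid | C/C=C(\C)C(=O)O | starting material
26 | (E)-2-methylbut-2-enoic 2,4,6-trichlorobenzoic anhydride (not isolated) | C/C=C(\C)C(=O)OC(=O)c1c(Cl)cc(Cl)cc1Cl | intermediate
27 | CNP0263368.1, (1S,3S,4S,6S)-4-[(4E)-6-hydroxy-6-methyl-3-oxohepta-1,4-dien-2-yl]-1-methyl-2-oxo-7-oxabicyclo[4.1.0]heptan-3-yl (2E)-2-methylbut-2-enoate | C=C(C(=O)/C=C/C(C)(C)O)[C@@H]1C[C@@H]2O[C@]2(C)C(=O)[C@H]1OC(=O)/C(C)=C/C | target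

**Summary**
Total step count: 18. Longest linear sequence: 16 steps (steps 1–10, then 13–18); the aldehyde branch is 2 steps (11–12).

Steps most likely to fail:

Step 7 (SeO2 allylic oxidation; moderate yield, possible attack at the ring C5–H). Fallback: from 9, ene-type chlorination with Ca(OCl)2 and solid CO2 in CH2Cl2/H2O at 0 °C gives the allylic chloride F3. Displacement with KOAc and 18-crown-6 in MeCN at 60 °C gives the allylic acetate F4. Methanolysis with K2CO3 in MeOH at 0 °C returns to the route at 10.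

Step 13 (lithium enolate of a reactive α-methylene ketone; Michael self-addition or retro-aldol possible). Fallback: from 13, Me3SiOTf and Et3N in CH2Cl2 at 0 °C give the isolable 2-(trimethylsilyloxy)-1,3-diene F5. Mukaiyama aldol addition of it to 17 pre-complexed with BF3·OEt2 (CH2Cl2, −78 °C, short contact to spare the epoxide) and aqueous work-up return to the route at 19.

Step 4 (facial selectivity of the hydride, on which the epoxide configuration depends). Fallback: if reduction of 6 gives the C1-epimeric allylic alcohol F1 (1-OH cis to the 6-OTBS group), it is inverted rather than re-reduced. Mitsunobu reaction with 4-nitrobenzoic acid, PPh3 and diisopropyl azodicarboxylate (DIAD) in toluene at 0 °C gives the inverted 4-nitrobenzoate F2. K2CO3 in MeOH at 0 °C then returns to the route at 7.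

**Further compounds**
F1 | step 4 | C1-epimer of 7 (1-OH trans to the C5 isopropenyl, cis to 6-OTBS) | C=C(C)[C@@H]1CC=C(C)[C@@H](O)[C@H]1O[Si](C)(C)C(C)(C)C
F2 | step 4 | 4-nitrobenzoate of 7 (ester oxygen cis to the C5 isopropenyl) | C=C(C)[C@@H]1CC=C(C)[C@H](OC(=O)c2ccc(cc2)[N+](=O)[O-])[C@H]1O[Si](C)(C)C(C)(C)C
F3 | step 7 | allylic chloride: C5 substituent 3-chloroprop-1-en-2-yl, ring as in 9 | C=C(CCl)[C@@H]1C[C@@H]2O[C@]2(C)[C@H](O[Si](CC)(CC)CC)[C@H]1O[Si](C)(C)C(C)(C)C
F4 | step 7 | allylic acetate: C5 substituent 3-acetoxyprop-1-en-2-yl, ring as in 9 | C=C(COC(C)=O)[C@@H]1C[C@@H]2O[C@]2(C)[C@H](O[Si](CC)(CC)CC)[C@H]1O[Si](C)(C)C(C)(C)C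
F5 | step 13 | 2-(trimethylsilyloxy)-1,3-diene from 13: C5 substituent 3-(trimethylsilyloxy)buta-1,3-dien-2-yl, ring as in 9 | C=C(C(=C)O[Si](C)(C)C)[C@@H]1C[C@@H]2O[C@]2(C)[C@H](O[Si](CC)(CC)CC)[C@H]1O[Si](C)(C)C(C)(C)C
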